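The target is cut into an ε-viniferin-type dihydrobenzofuran (resorcinol rings A and B) and an indanone (resorcinol ring C), both drawn from one deoxybenzoin by dynamic kinetic reduction. Everything rests on closing the dihydrofuran through its aryl ether bond O–C11a instead of the benzylic C7b–O bond. The key step exploits that C11a and C9a both flank C10a and both lie meta to the C13a oxygen of ring A: in a (1R,2R)-triarylethanol carrying a 2,6-dichloro-4-methoxyphenyl ring, base turns either C–Cl into a methoxy-polarised aryne and the tethered alkoxide adds at C11a, leaving C7b and C8b untouched. The surviving chlorine on C9a then joins the indanone, and a cationic eight-membered ring closure follows.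

Key step: step 5

Atom labels (resveratrol-oligomer usage): unit a = C7a aryl (4-oxygenated phenyl)–C7a–C8a–ring A (C9a–C14a, oxygens on C11a and C13a); unit b = C7b aryl–C7b(O)–C8b–ring B (C9b–C14b, oxygens on C11b and C13b); unit c = C7c aryl–C7c–C8c–ring C (C9c–C14c, oxygens on C11c and C13c). Bonds between units: C8a–C8c, C7a–C10c, C7c–C10b, C8b–C10a, C7b–O–C11a. Target configuration: 7aR, 8aS, 7bR, 8bR, 7cR, 8cR; the C7a aryl is cis to ring A on the indane, and the five- and eight-membered rings are trans-fused.

Remark: all eight phenols are carried as methyl ethers; it is assumed that BBr3 frees them without opening the trans-dihydrobenzofuran, as is usual for permethylated resveratrol oligomers.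

Step 1
Reactants: 1 4'-methoxyacetophenone; 2 1-bromo-3,5-dimethoxybenzene
Product: 3 2-(3,5-dimethoxyphenyl)-1-(4-methoxyphenyl)ethan-1-one
Conditions: Pd2(dba)3 (1 mol%), Xantphos (2.5 mol%), NaOtBu, THF, 70 °C
Reagents that add atoms: none
Why: Palladium-catalysed α-arylation of an aryl methyl ketone; the wide-bite-angle ligand should stop at mono-arylation because the deoxybenzoin enolate is more hindered and less nucleophilic.

Step 2
Reactants: 4 3,5-dichloroanisole
Product: 6 2-bromo-1,3-dichloro-5-methoxybenzene, via aryllithium 5 (not isolated)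
Conditions: n-BuLi, THF, −78 °C; then BrCCl2CCl2Br, −78 → 0 °C
Reagents that add atoms: 1,2-dibromo-1,1,2,2-tetrachloroethane, BrC(Cl)(Cl)C(Cl)(Cl)Br
Why: Directed ortho-lithiation at the C–H flanked by both chlorines (the most acidic position), then electrophilic bromination of the aryllithium, which does not lose LiCl at −78 °C.

Step 3
Reactants: 3 deoxybenzoin; 6 2-bromo-1,3-dichloro-5-methoxybenzene
Product: 7 (±)-2-(2,6-dichloro-4-methoxyphenyl)-2-(3,5-dimethoxyphenyl)-1-(4-methoxyphenyl)ethan-1-one
Conditions: Pd(OAc)2 (3 mol%), XPhos (6 mol%), NaOtBu, toluene, 90 °C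
Reagents that add atoms: none
Why: Palladium-catalysed ketone α-arylation; oxidative addition should be selective for C–Br over the two C–Cl bonds, the doubly benzylic product cannot be arylated again, and the new centre is racemic and labile.

Step 4
Reactants: 7 triaryl ketone
Product: 8 (1R,2R)-2-(2,6-dichloro-4-methoxyphenyl)-2-(3,5-dimethoxyphenyl)-1-(4-methoxyphenyl)ethan-1-ol
Conditions: RuCl(p-cymene)[(R,R)-TsDPEN] (2 mol%), HCO2H/Et3N (5:2), DMF, 40 °C
Reagents that add atoms: none
Why: Noyori–Ikariya asymmetric transfer hydrogenation with dynamic kinetic resolution: C8b epimerises through the enol, the (R,R) catalyst should give the (R)-carbinol at C7b, and it should reduce faster the ketone enantiomer for which this is also the Felkin–Anh face (hydride anti to the bulky 2,6-dichloroaryl group), which gives the (1R,2R) isomer.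

Step 5
Reactants: 8 (1R,2R)-triarylethanol
Product: 10 (2R,3R)-4-chloro-3-(3,5-dimethoxyphenyl)-6-methoxy-2-(4-methoxyphenyl)-2,3-dihydro-1-benzofuran, via aryne alkoxide 9 (not isolated)
Conditions: LiTMP (lithium 2,2,6,6-tetramethylpiperidide, from the amine and n-BuLi, 2.3 equiv), THF, −78 → 0 °C; aq NH4Cl
Reagents that add atoms: none
Why: LiTMP first forms the lithium alkoxide and then removes H12a (or its twin H14a), which is acidified by the flanking chlorine and the C13a methoxy group, and loss of LiCl gives aryne 9 next to C10a; the tethered alkoxide adds to the proximal aryne carbon in a 5-exo-dig mode to close the dihydrofuran ring (O, C7b, C8b, C10a, C11a), and the C12a aryllithium so formed is protonated on quench. The closest known reaction type is the base-mediated intramolecular addition of an alkoxide to an aryne generated from a haloarene (benzyne cyclisation to 2,3-dihydrobenzofurans). No stereocentre is made: C7b and C8b are set in step 4 and keep their configuration because no bond to either is broken, so the (1R,2R) alcohol should give the trans-(2R,3R) ring. Regiochemistry has two safeguards: the tether allows attack only at C11a, and the C13a methoxy group beside the triple bond polarises the aryne so that the nucleophile adds at the carbon meta to it (C11a) while the carbanion rests ortho to it (C12a). Because the two chlorines are equivalent by rotation of ring A, either aryne gives the same product and the other chlorine ends on C9a. Over-reaction to a second aryne should be held back by the base stoichiometry and by the product persisting as the C12a aryllithium until the quench.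

Step 6
Reactants: 3 deoxybenzoin; 11 tert-butyl bromoacetate
Product: 12 (±)-tert-butyl 3-(3,5-dimethoxyphenyl)-4-(4-methoxyphenyl)-4-oxobutanoate
Conditions: KOtBu, THF, 0 °C; then 11, 0 → 25 °C
Reagents that add atoms: none
Why: SN2 alkylation of the stabilised deoxybenzoin enolate with an α-bromo ester; the new α-centre is racemic and epimerisable.

Step 7
Reactants: 12 γ-keto ester
Product: 13 tert-butyl (3S,4S)-3-(3,5-dimethoxyphenyl)-4-hydroxy-4-(4-methoxyphenyl)butanoate
Conditions: RuCl(p-cymene)[(S,S)-TsDPEN] (2 mol%), HCO2H/Et3N (1:2), DMF, 40 °C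
Reagents that add atoms: none
Why: Asymmetric transfer hydrogenation with dynamic kinetic resolution as in step 4, now with the (S,S) catalyst: the α-aryl centre racemises via the enol, hydride should give the (S)-carbinol, and the Felkin–Anh-matched ketone enantiomer (aryl anti to hydride) should react faster, setting C8c as 3S; the C7c carbinol centre is lost again in step 12.

Step 8
Reactants: 13 hydroxy ester
Product: 14 tert-butyl (3S,4S)-4-[(tert-butyldimethylsilyl)oxy]-3-(3,5-dimethoxyphenyl)-4-(4-methoxyphenyl)butanoate
Conditions: TBSOTf, 2,6-lutidine, CH2Cl2, −78 → 0 °C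
Reagents that add atoms: tert-butyldimethylsilyl trifluoromethanesulfonate, CC(C)(C)[Si](C)(C)OS(=O)(=O)C(F)(F)F
Why: Silyl ether formation masks the benzylic alcohol against lactonisation in the strongly basic step 10 and leaves an ionisable group for step 12.

Step 9
Reactants: 14 silyl ether
Product: 15 tert-butyl (3S,4S)-3-(2-bromo-3,5-dimethoxyphenyl)-4-[(tert-butyldimethylsilyl)oxy]-4-(4-methoxyphenyl)butanoate
Conditions: NBS, MeCN, 0 °C
Reagents that add atoms: N-bromosuccinimide, O=C1CCC(=O)N1Br
Why: Electrophilic aromatic bromination; the 3,5-dimethoxyphenyl ring is far more nucleophilic than the anisyl ring and should react at C10c (ortho to the side chain, para to a methoxy group) in preference to the position between the two methoxy groups.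

Step 10
Reactants: 15 aryl bromide
Product: 17 (3S)-3-[(S)-[(tert-butyldimethylsilyl)oxy](4-methoxyphenyl)methyl]-5,7-dimethoxy-2,3-dihydro-1H-inden-1-one, via C10c aryllithium 16 (not isolated)
Conditions: t-BuLi (2.1 equiv), THF, −78 → −20 °C; aq NH4Cl
Reagents that add atoms: none
Why: Parham cyclisation: bromine–lithium exchange and 5-exo attack of the aryllithium on the tert-butyl ester close the indanone (C7a–C10c bond); C8c is not touched.

Step 11
Reactants: 17 indanone; 10 chloro-dihydrobenzofuran
Product: 18 (2R,3S)-3-[(S)-[(tert-butyldimethylsilyl)oxy](4-methoxyphenyl)methyl]-2-[(2R,3R)-3-(3,5-dimethoxyphenyl)-6-methoxy-2-(4-methoxyphenyl)-2,3-dihydro-1-benzofuran-4-yl]-5,7-dimethoxy-2,3-dihydro-1H-inden-1-one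
Conditions: Pd2(dba)3 (2.5 mol%), P(t-Bu)3·HBF4 (6 mol%), NaOtBu, toluene, 80 °C; then DBU (cat.), CH2Cl2, 25 °C
Reagents that add atoms: none
Why: Palladium-catalysed α-arylation of the indanone enolate with the aryl chloride joins the halves at C8a–C9a; C8a is epimerisable next to the ketone and should settle trans to the C8c substituent under the DBU equilibration.

Step 12
Reactants: 18 coupled indanone
Product: 20 heptamethyl C7a ketone (target skeleton lacking the C7a aryl; C7a is the indanone carbonyl), via C7c cation 19 (not isolated)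
Conditions: BF3·OEt2, 2,6-di-tert-butyl-4-methylpyridine, CH2Cl2 (0.005 M), −78 → −30 °C
Reagents that add atoms: none
Why: Intramolecular Friedel–Crafts alkylation: BF3 ionises the silyl ether to the 4-methoxybenzyl cation 19, which C10b of ring B (para and ortho to its methoxy groups) attacks to close the eight-membered ring; the trans C8a/C8c arrangement rules out closure onto C14a, attack on the rotamer with H8c eclipsing the C7c aryl (least allylic 1,3-strain) and anti to C9c should set C7c as R, and the hindered pyridine buffers the acid so that no alkene is re-protonated.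

Step 13
Reactants: 20 heptamethyl ketone; 21 4-methoxyphenylmagnesium bromide
Product: 22 C7a tertiary alcohol (C7a aryl anti to ring A; hydroxyl syn to ring A)
Conditions: 21, anhydrous CeCl3, THF, −78 → 0 °C; aq NH4Cl
Reagents that add atoms: none
Why: 1,2-Addition of an organocerium reagent (from the Grignard reagent and CeCl3), which should add to the hindered, enolisable ketone without deprotonating C8a; the new carbinol centre is lost in step 14.

Step 14
Reactants: 22 tertiary alcohol
Product: 24 octamethyl ether of the target (7aR,8aS,7bR,8bR,7cR,8cR), via C7a cation 23 (not isolated)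
Conditions: Et3SiH, CF3CO2H, CH2Cl2, −40 → 0 °C
Reagents that add atoms: none
Why: Ionic hydrogenation: the acid ionises the doubly benzylic alcohol to cation 23 and triethylsilane should deliver hydride to the face anti to ring A on the neighbouring C8a, which places the C7a aryl cis to ring A (7aR).

Step 15
Reactants: 24 octamethyl ether
Product: 25 target
Conditions: BBr3, CH2Cl2, −78 → 25 °C; then MeOH, H2O
Reagents that add atoms: none
Why: Lewis acid cleavage of all eight aryl methyl ethers; no stereocentre is touched and the trans-dihydrobenzofuran should survive.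

Compound list
1 | 4'-methoxyacetophenone | CC(=O)c1ccc(OC)cc1 | starting material
2 | 1-bromo-3,5-dimethoxybenzene | COc1cc(Br)cc(OC)c1 | starting material
3 | 2-(3,5-dimethoxyphenyl)-1-(4-methoxyphenyl)ethan-1-one | COc1ccc(cc1)C(=O)Cc1cc(OC)cc(OC)c1 | intermediate
4 | 3,5-dichloroanisole | COc1cc(Cl)cc(Cl)c1 | starting material
5 | (2,6-dichloro-4-methoxyphenyl)lithium | COc1cc(Cl)c([Li])c(Cl)c1 | intermediate
6 | 2-bromo-1,3-dichloro-5-methoxybenzene | COc1cc(Cl)c(Br)c(Cl)c1 | intermediate
7 | (±)-2-(2,6-dichloro-4-methoxyphenyl)-2-(3,5-dimethoxyphenyl)-1-(4-methoxyphenyl)ethan-1-one | COc1ccc(cc1)C(=O)C(c1cc(OC)cc(OC)c1)c1c(Cl)cc(OC)cc1Cl | intermediate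
8 | (1R,2R)-2-(2,6-dichloro-4-methoxyphenyl)-2-(3,5-dimethoxyphenyl)-1-(4-methoxyphenyl)ethan-1-ol | COc1ccc(cc1)[C@H](O)[C@H](c1cc(OC)cc(OC)c1)c1c(Cl)cc(OC)cc1Cl | intermediate
9 | lithium alkoxide of 8 with ring A as the C11a≡C12a aryne | [Li+].COc1ccc(cc1)[C@H]([O-])[C@H](c1cc(OC)cc(OC)c1)C1=C(Cl)C=C(OC)C#C1 | intermediate
10 | (2R,3R)-4-chloro-3-(3,5-dimethoxyphenyl)-6-methoxy-2-(4-methoxyphenyl)-2,3-dihydro-1-benzofuran | COc1cc(OC)cc(c1)[C@@H]1c2c(Cl)cc(OC)cc2O[C@H]1c1ccc(OC)cc1 | intermediate
11 | tert-butyl bromoacetate | CC(C)(C)OC(=O)CBr | starting material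
12 | (±)-tert-butyl 3-(3,5-dimethoxyphenyl)-4-(4-methoxyphenyl)-4-oxobutanoate | COc1ccc(cc1)C(=O)C(CC(=O)OC(C)(C)C)c1cc(OC)cc(OC)c1 | intermediate
13 | tert-butyl (3S,4S)-3-(3,5-dimethoxyphenyl)-4-hydroxy-4-(4-methoxyphenyl)butanoate | COc1ccc(cc1)[C@@H](O)[C@@H](CC(=O)OC(C)(C)C)c1cc(OC)cc(OC)c1 | intermediate
14 | tert-butyl (3S,4S)-4-[(tert-butyldimethylsilyl)oxy]-3-(3,5-dimethoxyphenyl)-4-(4-methoxyphenyl)butanoate | COc1ccc(cc1)[C@@H](O[Si](C)(C)C(C)(C)C)[C@@H](CC(=O)OC(C)(C)C)c1cc(OC)cc(OC)c1 | intermediate
15 | tert-butyl (3S,4S)-3-(2-bromo-3,5-dimethoxyphenyl)-4-[(tert-butyldimethylsilyl)oxy]-4-(4-methoxyphenyl)butanoate | COc1ccc(cc1)[C@@H](O[Si](C)(C)C(C)(C)C)[C@@H](CC(=O)OC(C)(C)C)c1cc(OC)cc(OC)c1Br | intermediate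
16 | C10c aryllithium from 15 | COc1ccc(cc1)[C@@H](O[Si](C)(C)C(C)(C)C)[C@@H](CC(=O)OC(C)(C)C)c1cc(OC)cc(OC)c1[Li] | intermediate
17 | (3S)-3-[(S)-[(tert-butyldimethylsilyl)oxy](4-methoxyphenyl)methyl]-5,7-dimethoxy-2,3-dihydro-1H-inden-1-one | COc1ccc(cc1)[C@@H](O[Si](C)(C)C(C)(C)C)[C@H]1CC(=O)c2c(OC)cc(OC)cc12 | intermediate
18 | (2R,3S)-3-[(S)-[(tert-butyldimethylsilyl)oxy](4-methoxyphenyl)methyl]-2-[(2R,3R)-3-(3,5-dimethoxyphenyl)-6-methoxy-2-(4-methoxyphenyl)-2,3-dihydro-1-benzofuran-4-yl]-5,7-dimethoxy-2,3-dihydro-1H-inden-1-one | COc1ccc(cc1)[C@@H](O[Si](C)(C)C(C)(C)C)[C@H]1[C@@H](C(=O)c2c(OC)cc(OC)cc12)c1cc(OC)cc2O[C@@H](c3ccc(OC)cc3)[C@H](c3cc(OC)cc(OC)c3)c12 | intermediate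
19 | C7c 4-methoxybenzyl cation from 18 | COc1ccc(cc1)[CH+][C@H]1[C@@H](C(=O)c2c(OC)cc(OC)cc12)c1cc(OC)cc2O[C@@H](c3ccc(OC)cc3)[C@H](c3cc(OC)cc(OC)c3)c12 | intermediate
20 | heptamethyl C7a ketone: target skeleton lacking the C7a aryl, C7a as the indanone carbonyl; C8a, C8c, C7c, C7b and C8b arranged in space as in the target | O=C1c2c(OC)cc(OC)cc2[C@H]2[C@H](c3ccc(OC)cc3)c3c(OC)cc(OC)cc3[C@@H]3c4c(cc(OC)cc4[C@H]12)O[C@H]3c1ccc(OC)cc1 | intermediate
21 | 4-methoxyphenylmagnesium bromide | COc1ccc([Mg]Br)cc1 | starting material
22 | C7a tertiary alcohol: 20 with a 4-methoxyphenyl group (the C7a aryl) on C7a anti to ring A and the hydroxyl syn to it | COc1ccc(cc1)[C@@]1(O)c2c(OC)cc(OC)cc2[C@H]2[C@H](c3ccc(OC)cc3)c3c(OC)cc(OC)cc3[C@@H]3c4c(cc(OC)cc4[C@H]12)O[C@H]3c1ccc(OC)cc1 | intermediate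
23 | C7a carbocation from 22 | COc1ccc(cc1)[C+]1c2c(OC)cc(OC)cc2[C@H]2[C@H](c3ccc(OC)cc3)c3c(OC)cc(OC)cc3[C@@H]3c4c(cc(OC)cc4[C@H]12)O[C@H]3c1ccc(OC)cc1 | intermediate
24 | octamethyl ether of the target (7aR,8aS,7bR,8bR,7cR,8cR) | COc1ccc(cc1)[C@@H]1c2c(OC)cc(OC)cc2[C@H]2[C@H](c3ccc(OC)cc3)c3c(OC)cc(OC)cc3[C@@H]3c4c(cc(OC)cc4[C@H]12)O[C@H]3c1ccc(OC)cc1 | intermediate
25 | target (7aR,8aS,7bR,8bR,7cR,8cR) | Oc1ccc([C@@H]2c3c(O)cc(O)cc3[C@H]3[C@H](c4ccc(O)cc4)c4c(O)cc(O)cc4[C@@H]4c5c(cc(O)cc5[C@H]23)O[C@H]4c2ccc(O)cc2)cc1 | target

Total step count: 15. Longest linear sequence: 11 steps (steps 1 and 6 to 15).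

Steps most likely to fail

Step 12. The C7c cation may lose the C8c proton faster than the eight-membered ring closes, and the resulting benzylidene would isomerise to an indenone or lose the C8c configuration. The fallback inverts the order in which the two halves are joined and sets out from 17 and 10, before step 11. Under the same buffered BF3 conditions, with 10 in excess, the cation from 17 should alkylate ring B of 10 at C10b in an intermolecular Friedel–Crafts reaction. Ring A should be the less reactive partner, because C14a is flanked by the chlorine and C12a lies hindered between two oxygens, and no five-membered-ring trap is present in 17. This should give the C7c–C10b-linked seco-ketone (3R)-3-[(R)-{2-[(2R,3R)-4-chloro-6-methoxy-2-(4-methoxyphenyl)-2,3-dihydro-1-benzofuran-3-yl]-4,6-dimethoxyphenyl}(4-methoxyphenyl)methyl]-5,7-dimethoxy-2,3-dihydro-1H-inden-1-one F1. The eight-membered ring is then closed at C8a–C9a by intramolecular palladium-catalysed α-arylation of the indanone enolate with the C9a chloride (Pd2(dba)3, P(t-Bu)3·HBF4, NaOtBu, toluene, high dilution, 80 °C). The ring fusion should equilibrate to trans through the enolate, and the route is rejoined at 20.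

Step 11. Oxidative addition into the hindered, electron-rich C9a–Cl bond and reductive elimination at a secondary enolate carbon may be too slow, so that enolate self-condensation or loss of chlorine takes over. The fallback is a transition-metal-free arylation through a second aryne, setting out from 10 and 17. LiTMP in THF (−78 → 0 °C) should remove H14a of 10, which lies between the chlorine and the methoxy group, and loss of LiCl gives the C9a≡C14a aryne. The pre-formed lithium enolate of 17 should add at C9a, the carbon meta to the C13a methoxy group, and the C14a carbanion is protonated on quench. This returns directly to 18 after the same DBU equilibration; no new compound is made: none F0.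

Step 5. A second metalation and aryne formation at the remaining chlorine, addition of the amide base to the aryne, or fragmentation of the benzylic alkoxide may erode the ring closure. The fallback forms the same O–C11a bond by palladium-catalysed intramolecular C–O coupling of 8 (Pd(OAc)2, 2-(di-tert-butylphosphino)-1,1'-binaphthyl, Cs2CO3, toluene, 80 °C). Oxidative addition into either of the equivalent C–Cl bonds, alkoxide binding and C–O reductive elimination should give 10 directly with the second chlorine intact; no new compound is made: none F0.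

Further compounds
F1 | step 12 | (3R)-3-[(R)-{2-[(2R,3R)-4-chloro-6-methoxy-2-(4-methoxyphenyl)-2,3-dihydro-1-benzofuran-3-yl]-4,6-dimethoxyphenyl}(4-methoxyphenyl)methyl]-5,7-dimethoxy-2,3-dihydro-1H-inden-1-one | COc1ccc(cc1)[C@@H]([C@H]1CC(=O)c2c(OC)cc(OC)cc12)c1c(OC)cc(OC)cc1[C@@H]1c2c(Cl)cc(OC)cc2O[C@H]1c1ccc(OC)cc1
F0 | step 11 | none | none
F0 | step 5 | none | none
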